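## Structural features

The target is a depsidone: benzene rings A and B are joined twice, by the diaryl ether a5–O–b1 and by the ester a4–C(=O)–O–b2, which together close a central seven-membered lactone. Ring A (a1 OMe, a2 H, a3 Me, a4 ester carbonyl, a5 ether O, a6 CH2OH) is pentasubstituted; ring B (b1 ether O, b2 ester O, b3 Me, b4 OH, b5 lactone carbonyl, b6 lactol carbon) is hexasubstituted and carries a fused five-membered lactol–lactone (a 3-hydroxyphthalide). The only stereocentre is the lactol carbon on b6, (R); it has no stereogenic neighbour, and as the cyclic hemiacetal of an ortho-formyl benzoic acid it can epimerise by ring opening. Fragile groups are the aryl ester of the seven-membered ring (bases, nucleophiles), the lactol, and the electron-rich benzylic alcohol on a6 (strong acid). The real difficulty is regiochemical: two crowded arenes must be joined through two adjacent heteroatom links, the catechol oxygens b1 and b2 must be told apart, and five different substituents must be placed around ring A. The key step exploits that ring A can be cut into three two-carbon units, a5≡a6, a1≡a2 and a3≡a4, each already bearing its substituents, and that every bond to be formed can be placed inside a tether: a4 and a5 through the ortho oxygens b2 and b1 of ring B, a6 and a1 through the a6 CH2O group and the a1 oxygen, which are ortho and can be bridged by one silicon atom. A bridge from the a6 CH2O group to carbon a2 is not an option, because a6 and a2 are meta and three atoms cannot span them; this is why silicon sits on the a1 oxygen in 27 and 28.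

## Logic of the disconnections

34 from 33 from 31: the two acetyl C–O bonds are cut, and behind them the configuration at the lactol carbon. The centre is set last because it equilibrates through the open formyl acid; taking it from the racemate 31 by dynamic kinetic acylation lets all material converge on one enantiomer. The forward steps need an enzyme that distinguishes the two lactol enantiomers while they interconvert, and a deacylation that is neutral enough not to racemise 34.

31 from 30: the lactol C–O bond is opened (ring–chain), and the phenol, the acid, the aldehyde and a2–H are traced back to a methoxymethyl ether, a tert-butyl ester, a dimethyl acetal and a C-silyl group. All four fall in one acid operation, so no separate deprotections are needed. The forward step must spare the benzylic alcohol and the aryl ester.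

30 from 29 from 28: the a1 O–CH3 bond is cut and the a1 oxygen and the a6 CH2O oxygen are reconnected through silicon. This exposes the tether that makes the ring synthesis regiospecific. The forward steps need a fluoride cleavage that leaves the aryl ester alone and a methylation that finds only the a1 phenol, which holds because b4 is still masked.

28 from 27 (key): a4–a5, a6–a1 and a2–a3 are cut, turning ring A into three alkynes. This removes three rings and three skeletal bonds at once and reduces the problem to ring B plus three small alkynes. The forward step must be chemoselective for the intramolecular path and tolerate two ynol ethers, an ynoate and a seven-membered tether.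

27 from 24 and 25: the b2 O–acyl bond is cut. The ynoate is the most electrophilic and base-sensitive unit and therefore enters last. The acylation must proceed without free acid touching the ynol ethers.

24 from 23: the b2 allyl ether is restored. b2 has to be masked through base and organolithium chemistry and then freed under neutral conditions in the presence of both ynol ethers.

23 from 17, 18 and 19: both Si–O bonds are cut. The unsymmetrical dialkoxysilane is assembled from a primary alcohol, a dichlorosilane and a silyl ynolate. The forward step needs mono-substitution of 18 and silylation of the ynolate at oxygen.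

17 from 14, 13, 10 and 11: the a6–CH2 bond (a one-carbon electrophile), the acetal and the b1 O–vinyl bond are cut. This is the standard route to aryl ynol ethers and brings in a5 and a6 from 11. It demands that ring B survive n-BuLi, which fixes the tert-butyl ester and the acetal as protecting groups.

10 from 8: the b6–CHO bond is cut. b6 is the only free position ortho to the b1 phenol, so phenoxide-directed formylation can only go there; the position is hindered by the neighbouring ester.

8 from 5, 4 and 3: the b1 C–O bond is traced to a C–Br bond, and the two ethers are removed. Bromine marks b1 while the two phenols of 3 differ enough (one chelated to the ester, one not) to be protected one after the other. The forward sequence needs a bromine–lithium exchange that is faster than attack on the ester.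

3 from 2 from 1: the C–Br bond and the tert-butyl ester are cut, leading to commercial 1, which already holds b2–O, b3–Me, b4–O and the b5 carboxyl.

## Other disconnections considered

Alternative 1: Ring B is cut at b1–b6 and b4–b5, so that it arises from the electron-rich diene A2 (which carries ring A as an aryloxy group) and the enantiopure bromobutenolide A3. The forward key step is a [4+2] cycloaddition followed by loss of the halide and an alkoxy group, giving the aromatic ring B already fused to the (R)-benzyloxyphthalide, A1.
- In favour: aromatising cycloadditions of this diene class with halogenated dienophiles are well-precedented, the regiochemistry follows from the polarisation of both partners, b1 and b2 are different from the start, and the stereocentre is carried as a stable benzyl acetal with no resolution.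
- Against here: A2 is a hindered, acid-labile ketene acetal that must be made from a fully substituted ring A phenol. Ring A needs its own synthesis. The basic aromatisation could epimerise the acetal centre. After A1 the seven-membered lactone still has to be closed and the benzyl acetal hydrogenolysed beside a benzylic C–O bond.
- Comparison: Alternative 1 builds ring B onto a finished ring A, the chosen plan the reverse. On mechanistic precedent and on the source of chirality Alternative 1 is the better of the two, and it is more convergent. It is the equal of the chosen plan on the lability of the final free lactol, and it is not shorter in total step count because two arene syntheses and a separate lactonisation are needed.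

Alternative 2: The cuts are b1 O–a5, a4–C(=O) and C(=O)–O(b2). The forward key step combines the catechol A5, the fluoro-iodoarene A6 and carbon monoxide A7 in one pot: nucleophilic aromatic substitution, then palladium-catalysed carbonylative lactonisation, giving A4.
- In favour: it is the most convergent of all plans, forming three bonds and the seven-membered ring from two arenes, and each elementary step is a known reaction type. On step count and on precedent it is better than the chosen plan.
- Against here: nothing decides which oxygen of A5 displaces fluoride, so the isomer with ether and ester interchanged is a likely by-product. The iodide is flanked by two ortho groups, and A7 is a toxic gas. A4 is at the wrong oxidation level at two carbons: the a6 aldehyde must be reduced, and the phthalide CH2 oxidised to the lactol in competition with two aryl methyl groups and a benzylic alcohol. A benzyl ether then has to be removed next to a benzylic C–O bond.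
- Comparison: the chosen plan spends its early steps making b1 and b2 different and carries the lactol carbon at the aldehyde level throughout, which is exactly what Alternative 2 lacks. The enantiomer would have to be obtained in the same enzymatic way, so on that point the two are equal.

Alternative 3: The lactol ring is cut at b5–C(=O), the lactone C–O and the acetal C–O. The forward key step joins the ortho-bromo aldehyde A9, carbon monoxide A7 and benzyl alcohol A10 under a palladium catalyst with a chiral bisphosphine, giving the (R)-O-benzyl acetal A8.
- In favour: the stereocentre is set by catalysis on the complete depsidone and stored as a configurationally stable acetal. The racemic carbonylative closure to alkoxyphthalides is a known reaction type, and no resolution step is needed, which in principle makes it better than the chosen plan on stereocontrol.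
- Against here: an enantioselective version has no precedent, since the selectivity-determining event (alcohol addition to the aldehyde or acylpalladium) is reversible and weakly organised. The bromide is flanked by two ortho groups. Two benzyl groups must later be hydrogenolysed beside a benzylic C–O bond, after which the lactol is as labile as in the chosen plan.
- Comparison: Alternative 3 does nothing for the skeleton; A9 must first be made by the chosen key step or by another diaryl ether route, so it complements the chosen plan and does not replace it. In its asymmetric mode it is as speculative as the chosen key step (equal on mechanism), and it is longer overall.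

Key step: step 13

Remark on the tether: a diyne tied from the a6 CH2O group to a silicon on carbon a2 would join a6 to a2 and not to a1, so the silicon is bound to the a1 oxygen (silyl ynol ether). The bond made inside the tether is then a6–a1, the temporary ring is a six-membered 4H-1,3,2-benzodioxasiline, a2 carries SiMe3 (exchanged for hydrogen in step 16), and the a1 oxygen is methylated in step 15.

Assumption: the (R)-lactol 34 is taken to be configurationally stable enough in neutral, aprotic media at or below room temperature to be isolated; in base it racemises through the open formyl acid.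

## Steps

Step 1
Reactants: 1 2,4-dihydroxy-3-methylbenzoic acid
Product: 2 tert-butyl 2,4-dihydroxy-3-methylbenzoate
Conditions: tert-butyl 2,2,2-trichloroacetimidate (2 equiv), CH2Cl2/cyclohexane, 25 °C
Reagents that add atoms: tert-butyl 2,2,2-trichloroacetimidate, CC(C)(C)OC(=N)C(Cl)(Cl)Cl
Why: Imidate esterification: the carboxylic acid protonates the imidate and captures the tert-butyl cation, while the phenols do not react without a Lewis acid. The tert-butyl ester is chosen because, once flanked by two ortho groups, it resists n-BuLi in step 9 and falls with acid in step 16.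

Step 2
Reactants: 2 tert-butyl 2,4-dihydroxy-3-methylbenzoate
Product: 3 tert-butyl 5-bromo-2,4-dihydroxy-3-methylbenzoate
Conditions: N-bromosuccinimide (1.0 equiv), MeCN, 0 °C
Reagents that add atoms: N-bromosuccinimide, O=C1CCC(=O)N1Br
Why: Electrophilic aromatic bromination; C5 is the only free position ortho or para to both hydroxyl groups (C3 is blocked, C6 is meta to both and ortho to the ester). The bromine marks the future b1 oxygen.

Step 3
Reactants: 3 tert-butyl 5-bromo-2,4-dihydroxy-3-methylbenzoate
Product: 4 tert-butyl 5-bromo-2-hydroxy-3-methyl-4-(prop-2-en-1-yloxy)benzoate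
Conditions: allyl bromide (1.05 equiv), K2CO3 (1.1 equiv), acetone, 50 °C
Reagents that add atoms: allyl bromide, C=CCBr
Why: Williamson etherification; the 4-hydroxyl (para to the ester, ortho to bromine) is the more acidic and is not held in the hydrogen bond to the ester carbonyl that deactivates the 2-hydroxyl, so one equivalent of base should alkylate it selectively.

Step 4
Reactants: 4 tert-butyl 5-bromo-2-hydroxy-3-methyl-4-(prop-2-en-1-yloxy)benzoate
Product: 5 tert-butyl 5-bromo-2-(methoxymethoxy)-3-methyl-4-(prop-2-en-1-yloxy)benzoate
Conditions: NaH (1.2 equiv), chloromethyl methyl ether (1.3 equiv), THF, 0 to 25 °C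
Reagents that add atoms: chloromethyl methyl ether, COCCl
Why: Phenoxide alkylation; the chelated, hindered phenol needs full deprotonation to react. The resulting acetal-type ether is inert to bases and organolithiums and is removed in the final acid step; the reagent is a carcinogen and is handled as a solution in a closed system.

Step 5
Reactants: 5 tert-butyl 5-bromo-2-(methoxymethoxy)-3-methyl-4-(prop-2-en-1-yloxy)benzoate
Product: 8 tert-butyl 5-hydroxy-2-(methoxymethoxy)-3-methyl-4-(prop-2-en-1-yloxy)benzoate, via aryllithium 6 (not isolated), via aryl diisopropyl boronate 7 (not isolated)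
Conditions: B(OiPr)3 (1.5 equiv), n-BuLi (1.1 equiv), THF/toluene, −78 °C; then H2O2 (30 % aq.), NaHCO3, 0 °C
Reagents that add atoms: hydrogen peroxide, OO
Why: Bromine–lithium exchange with in situ borylation, then oxidation of the C–B bond: the borate is present when n-BuLi is added, so the aryllithium is trapped before it can attack the tert-butyl ester or the allyl ether. This turns the b1 bromide into the b1 phenol with b2 and b4 already differentiated.

Step 6
Reactants: 8 tert-butyl 5-hydroxy-2-(methoxymethoxy)-3-methyl-4-(prop-2-en-1-yloxy)benzoate
Product: 10 tert-butyl 2-formyl-3-hydroxy-6-(methoxymethoxy)-5-methyl-4-(prop-2-en-1-yloxy)benzoate, via hydroxymethyl phenol 9 (not isolated)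
Conditions: MgCl2 (2 equiv), Et3N (4 equiv), paraformaldehyde (6 equiv), THF, 66 °C
Reagents that add atoms: formaldehyde (as paraformaldehyde), C=O
Why: Magnesium phenoxide-directed ortho-formylation (Casnati–Skattebøl): formaldehyde is delivered inside the magnesium chelate to the only free ortho position, b6, and a second equivalent oxidises the benzylic alkoxide to the aldehyde by hydride transfer. No acid is involved, so the tert-butyl ester and the methoxymethyl ether survive.

Step 7
Reactants: 10 tert-butyl 2-formyl-3-hydroxy-6-(methoxymethoxy)-5-methyl-4-(prop-2-en-1-yloxy)benzoate; 11 trichloroethene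
Product: 13 tert-butyl 3-{[(E)-1,2-dichloroethenyl]oxy}-2-formyl-6-(methoxymethoxy)-5-methyl-4-(prop-2-en-1-yloxy)benzoate, via dichloroethyne 12 (not isolated)
Conditions: K2CO3 (1.5 equiv), DMF, 70 °C, under N2
Reagents that add atoms: none
Why: Base-mediated vinylation of a phenol with trichloroethene: dehydrochlorination gives dichloroethyne, to which the phenoxide adds anti to give the (E)-1,2-dichlorovinyl ether; the small linear electrophile tolerates the two ortho substituents. Dichloroethyne is toxic and is kept in solution under nitrogen and destroyed on work-up.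

Step 8
Reactants: 13 tert-butyl 3-{[(E)-1,2-dichloroethenyl]oxy}-2-formyl-6-(methoxymethoxy)-5-methyl-4-(prop-2-en-1-yloxy)benzoate
Product: 14 tert-butyl 3-{[(E)-1,2-dichloroethenyl]oxy}-2-(dimethoxymethyl)-6-(methoxymethoxy)-5-methyl-4-(prop-2-en-1-yloxy)benzoate
Conditions: HC(OMe)3 (5 equiv), MeOH, pyridinium p-toluenesulfonate (5 mol %), 40 °C
Reagents that add atoms: trimethyl orthoformate, COC(OC)OC; methanol, CO
Why: Acid-catalysed acetalisation with the orthoformate as water scavenger; it masks the aldehyde for the organolithium step. The weak pyridinium acid is chosen to spare the methoxymethyl ether, the tert-butyl ester and the chloro enol ether.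

Step 9
Reactants: 14 tert-butyl 3-{[(E)-1,2-dichloroethenyl]oxy}-2-(dimethoxymethyl)-6-(methoxymethoxy)-5-methyl-4-(prop-2-en-1-yloxy)benzoate
Product: 17 tert-butyl 2-(dimethoxymethyl)-3-[(3-hydroxyprop-1-yn-1-yl)oxy]-6-(methoxymethoxy)-5-methyl-4-(prop-2-en-1-yloxy)benzoate, via chloroalkynyl ether 15 (not isolated), via lithium aryloxyacetylide 16 (not isolated)
Conditions: n-BuLi (2.4 equiv), THF, −78 °C; then paraformaldehyde, −78 to 0 °C; NH4Cl (aq.)
Reagents that add atoms: formaldehyde (as paraformaldehyde), C=O
Why: Standard conversion of an aryl 1,2-dichlorovinyl ether into a lithium aryloxyacetylide (elimination of HCl, then chlorine–lithium exchange) followed by 1,2-addition to formaldehyde; this installs a5, a6 and the a6 CH2OH carbon. The tert-butyl ester is shielded by both ortho groups, and the acetal and ethers are inert to n-BuLi at −78 °C.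

Step 10
Reactants: 17 tert-butyl 2-(dimethoxymethyl)-3-[(3-hydroxyprop-1-yn-1-yl)oxy]-6-(methoxymethoxy)-5-methyl-4-(prop-2-en-1-yloxy)benzoate; 18 dichlorodi(propan-2-yl)silane; 19 ethynyl(trimethyl)silane
Product: 23 tert-butyl 2-(dimethoxymethyl)-3-[(3-{[di(propan-2-yl)({[(trimethylsilyl)ethynyl]oxy})silyl]oxy}prop-1-yn-1-yl)oxy]-6-(methoxymethoxy)-5-methyl-4-(prop-2-en-1-yloxy)benzoate, via chlorosilyl ether 20 (not isolated), via lithium trimethylsilylacetylide 21 (not isolated), via lithium silylynolate 22 (not isolated)
Conditions: 18 (3 equiv), imidazole, CH2Cl2, 0 °C, then excess 18 removed in vacuo; 19, n-BuLi, THF, −78 °C, then LiOOtBu (from t-BuOOH and LiN(SiMe3)2), −78 to 0 °C; the chlorosilane added at −78 °C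
Reagents that add atoms: tert-butyl hydroperoxide, CC(C)(C)OO
Why: The silicon tether is built by two O-silylations: excess 18 mono-silylates the primary alcohol, and the silyl ynolate (from oxidation of the lithium acetylide with the lithium peroxide) is then silylated at oxygen, as hindered chlorosilanes do with ynolates; attack at the silyl-bearing carbon is sterically disfavoured. The product is worked up cold and base-buffered because silyl ynol ethers are acid-labile and can undergo thermal oxygen-to-carbon silyl shift.

Step 11
Reactants: 23 tert-butyl 2-(dimethoxymethyl)-3-[(3-{[di(propan-2-yl)({[(trimethylsilyl)ethynyl]oxy})silyl]oxy}prop-1-yn-1-yl)oxy]-6-(methoxymethoxy)-5-methyl-4-(prop-2-en-1-yloxy)benzoate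
Product: 24 tert-butyl 2-(dimethoxymethyl)-3-[(3-{[di(propan-2-yl)({[(trimethylsilyl)ethynyl]oxy})silyl]oxy}prop-1-yn-1-yl)oxy]-4-hydroxy-6-(methoxymethoxy)-5-methylbenzoate
Conditions: Pd(PPh3)4 (5 mol %), morpholine (5 equiv), THF, 25 °C
Reagents that add atoms: none
Why: Palladium-catalysed allyl transfer (Tsuji–Trost deallylation): zerovalent palladium ionises the aryl allyl ether and morpholine captures the allyl unit. The neutral conditions leave both ynol ethers, the Si–O bonds, the acetal and the ester untouched.

Step 12
Reactants: 24 tert-butyl 2-(dimethoxymethyl)-3-[(3-{[di(propan-2-yl)({[(trimethylsilyl)ethynyl]oxy})silyl]oxy}prop-1-yn-1-yl)oxy]-4-hydroxy-6-(methoxymethoxy)-5-methylbenzoate; 25 but-2-ynoic acid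
Product: 27 tert-butyl 4-(but-2-ynoyloxy)-2-(dimethoxymethyl)-3-[(3-{[di(propan-2-yl)({[(trimethylsilyl)ethynyl]oxy})silyl]oxy}prop-1-yn-1-yl)oxy]-6-(methoxymethoxy)-5-methylbenzoate, via but-2-ynoic anhydride 26 (not isolated)
Conditions: 25 (2.4 equiv), N,N'-dicyclohexylcarbodiimide (1.2 equiv), CH2Cl2, 0 °C, filtration; then 24, Et3N, 4-(dimethylamino)pyridine (10 mol %), CH2Cl2, −20 to 0 °C
Reagents that add atoms: none
Why: Steglich-type acylation through the preformed symmetrical anhydride, so that no free carboxylic acid, which would add across the ynol ethers, meets the substrate. Low temperature and catalytic amine limit conjugate addition to the ynoate.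

Step 13
Reactants: 27 tert-butyl 4-(but-2-ynoyloxy)-2-(dimethoxymethyl)-3-[(3-{[di(propan-2-yl)({[(trimethylsilyl)ethynyl]oxy})silyl]oxy}prop-1-yn-1-yl)oxy]-6-(methoxymethoxy)-5-methylbenzoate
Product: 28 silicon-bridged depsidone: ring A a1–O–Si(iPr)2–O–CH2–a6; a2 SiMe3; a3 Me; ring B b3 Me; b4 OCH2OMe; b5 CO2tBu; b6 CH(OMe)2; rings joined by a5–O–b1 and a4–C(=O)–O–b2
Conditions: [Rh(cod)2]BF4 (10 mol %), rac-BINAP (10 mol %), activated with H2 then Ar, ClCH2CH2Cl, 25 °C, slow addition of 27 to 0.005 M
Reagents that add atoms: none
Why: Proposed new method: the cationic monovalent rhodium–bisphosphine fragment should bind the two electron-rich ynol ether units of the silicon-tethered 1,7-diyne and couple them oxidatively to a rhodacyclopentadiene, which forms a6–a1 and with it the six-membered dioxasiline ring (closure dictated by the O–Si–O–CH2 tether); the electron-poor ynoate, held over the metallacycle by the catechol of ring B, then inserts, and reductive elimination forms a2–a3 and a4–a5, closing ring A by the [2+2+2] path and the seven-membered lactone by bond formation across the b1–O / b2–O–C(=O) tether. The closest known reaction type is the rhodium-catalysed cyclotrimerisation of tethered triynes and of 1,6- or 1,7-diynes with alkynes, in which silicon-containing tethers, aryl ethynyl ethers and alkynoates are each known as single components; a silyl ynol ether, an aryl ynol ether and a seven-membered lactone tether in one substrate have no precedent. No stereocentre is formed. The step needs chemoselectivity for the intramolecular path over oligomerisation, which high dilution and the two tethers should secure, and regioselectivity, which is fixed because a4 can reach only a5 (the ester oxygen and the ether oxygen sit on the adjacent carbons b2 and b1) and a1 can reach only a6 (the tether spans exactly one ring bond), so only one arene isomer can form. Room temperature keeps the silyl ynol ether below the range of the thermal oxygen-to-carbon silyl shift.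

Step 14
Reactants: 28 silicon-bridged depsidone: ring A a1–O–Si(iPr)2–O–CH2–a6; a2 SiMe3; a3 Me; ring B b3 Me; b4 OCH2OMe; b5 CO2tBu; b6 CH(OMe)2
Product: 29 depsidone phenol–alcohol: ring A a1 OH; a2 SiMe3; a3 Me; a6 CH2OH; ring B b3 Me; b4 OCH2OMe; b5 CO2tBu; b6 CH(OMe)2
Conditions: Bu4NF (2.5 equiv), AcOH (3 equiv), THF, 0 °C
Reagents that add atoms: none
Why: Fluoride cleaves both Si–O bonds of the dialkoxysilane, driven by Si–F bond formation; acetic acid buffers the phenoxide and alkoxide so that the aryl ester is not attacked. The aryl C–Si bond at a2 is not cleaved under these conditions.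

Step 15
Reactants: 29 depsidone phenol–alcohol: ring A a1 OH; a2 SiMe3; a3 Me; a6 CH2OH; ring B b3 Me; b4 OCH2OMe; b5 CO2tBu; b6 CH(OMe)2
Product: 30 depsidone methyl ether: ring A a1 OMe; a2 SiMe3; a3 Me; a6 CH2OH; ring B b3 Me; b4 OCH2OMe; b5 CO2tBu; b6 CH(OMe)2
Conditions: MeI (3 equiv), K2CO3 (1.5 equiv), DMF, 25 °C
Reagents that add atoms: iodomethane, CI
Why: Williamson methylation; carbonate ionises only the a1 phenol (the benzylic alcohol is not deprotonated and the b4 phenol is still an ether), so methylation is selective for a1. No nucleophile able to open the aryl ester is present.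

Step 16
Reactants: 30 depsidone methyl ether: ring A a1 OMe; a2 SiMe3; a3 Me; a6 CH2OH; ring B b3 Me; b4 OCH2OMe; b5 CO2tBu; b6 CH(OMe)2
Product: 31 racemic target lactol: ring A a1 OMe; a2 H; a3 Me; a6 CH2OH; ring B b3 Me; b4 OH; b5–C(=O)–O–CH(OH)–b6 of either configuration
Conditions: CF3CO2H/CH2Cl2/H2O (10:10:1), 0 to 25 °C
Reagents that add atoms: water, O
Why: One acid operation: ipso-protodesilylation at a2 (activated by the ortho methoxy and para aryloxy groups), cleavage of the methoxymethyl ether, of the tert-butyl ester (alkyl–oxygen fission) and of the acetal. The liberated ortho-formyl acid closes to the five-membered lactol, the favoured ring tautomer; the stereocentre forms without control, giving the racemate.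

Step 17
Reactants: 31 racemic target lactol: ring A a1 OMe; a2 H; a3 Me; a6 CH2OH; ring B b3 Me; b4 OH; b5–C(=O)–O–CH(OH)–b6 of either configuration
Product: 33 (R)-lactol acetate with a6 CH2OAc: ring A a1 OMe; a3 Me; ring B b3 Me; b4 OH; b5–C(=O)–O–CH(OAc)–b6 with (R) configuration, via racemic lactol monoacetate 32 (not isolated)
Conditions: immobilised Burkholderia cepacia lipase, vinyl acetate (10 equiv), Et3N (0.2 equiv), toluene, 35 °C
Reagents that add atoms: vinyl acetate, C=COC(C)=O
Why: Lipase-catalysed transesterification under dynamic kinetic resolution conditions, a reaction type known for γ-hydroxybutenolide lactols: the lactol enantiomers interconvert through the open formyl acid (helped by the trace of amine) while the enzyme acylates one of them irreversibly. The (R) enantiomer is the one expected from the empirical size rule for lipases (fused aryl carbon large, lactone oxygen small) and has to be confirmed by screening; the acylated lactol can no longer ring-open, so its configuration is fixed. The primary alcohol is acetylated as well, which is harmless.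

Step 18
Reactants: 33 (R)-lactol acetate with a6 CH2OAc: ring A a1 OMe; a3 Me; ring B b3 Me; b4 OH; b5–C(=O)–O–CH(OAc)–b6 with (R) configuration
Product: 34 target: ring A a1 OMe; a2 H; a3 Me; a6 CH2OH; ring B b3 Me; b4 OH; b5–C(=O)–O–CH(OH)–b6 with (R) configuration at the lactol carbon
Conditions: immobilised Burkholderia cepacia lipase, butan-1-ol (6 equiv), tert-butyl methyl ether, 20 °C
Reagents that add atoms: none
Why: Lipase-catalysed alcoholysis of both acetates under neutral, non-aqueous conditions; the enzyme has the same enantiopreference as in step 17, so any (S)-acetate reacts more slowly and the (R) configuration is carried over. No base is present, which keeps ring opening and racemisation of the freed lactol to a minimum.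

## Compound list

1 | 2,4-dihydroxy-3-methylbenzoic acid | Cc1c(O)ccc(C(=O)O)c1O | starting material
2 | tert-butyl 2,4-dihydroxy-3-methylbenzoate | Cc1c(O)ccc(C(=O)OC(C)(C)C)c1O | intermediate
3 | tert-butyl 5-bromo-2,4-dihydroxy-3-methylbenzoate | Cc1c(O)c(Br)cc(C(=O)OC(C)(C)C)c1O | intermediate
4 | tert-butyl 5-bromo-2-hydroxy-3-methyl-4-(prop-2-en-1-yloxy)benzoate | Cc1c(OCC=C)c(Br)cc(C(=O)OC(C)(C)C)c1O | intermediate
5 | tert-butyl 5-bromo-2-(methoxymethoxy)-3-methyl-4-(prop-2-en-1-yloxy)benzoate | Cc1c(OCC=C)c(Br)cc(C(=O)OC(C)(C)C)c1OCOC | intermediate
6 | aryllithium: [5-(tert-butoxycarbonyl)-4-(methoxymethoxy)-3-methyl-2-(prop-2-en-1-yloxy)phenyl]lithium | Cc1c(OCC=C)c([Li])cc(C(=O)OC(C)(C)C)c1OCOC | intermediate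
7 | aryl diisopropyl boronate: dipropan-2-yl [5-(tert-butoxycarbonyl)-4-(methoxymethoxy)-3-methyl-2-(prop-2-en-1-yloxy)phenyl]boronate | Cc1c(OCC=C)c(B(OC(C)C)OC(C)C)cc(C(=O)OC(C)(C)C)c1OCOC | intermediate
8 | tert-butyl 5-hydroxy-2-(methoxymethoxy)-3-methyl-4-(prop-2-en-1-yloxy)benzoate | Cc1c(OCC=C)c(O)cc(C(=O)OC(C)(C)C)c1OCOC | intermediate
9 | hydroxymethyl phenol: tert-butyl 3-hydroxy-2-(hydroxymethyl)-6-(methoxymethoxy)-5-methyl-4-(prop-2-en-1-yloxy)benzoate | Cc1c(OCC=C)c(O)c(CO)c(C(=O)OC(C)(C)C)c1OCOC | intermediate
10 | tert-butyl 2-formyl-3-hydroxy-6-(methoxymethoxy)-5-methyl-4-(prop-2-en-1-yloxy)benzoate | Cc1c(OCC=C)c(O)c(C=O)c(C(=O)OC(C)(C)C)c1OCOC | intermediate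
11 | trichloroethene | ClC=C(Cl)Cl | starting material
12 | dichloroethyne | ClC#CCl | intermediate
13 | tert-butyl 3-{[(E)-1,2-dichloroethenyl]oxy}-2-formyl-6-(methoxymethoxy)-5-methyl-4-(prop-2-en-1-yloxy)benzoate | Cc1c(OCC=C)c(O/C(Cl)=C\Cl)c(C=O)c(C(=O)OC(C)(C)C)c1OCOC | intermediate
14 | tert-butyl 3-{[(E)-1,2-dichloroethenyl]oxy}-2-(dimethoxymethyl)-6-(methoxymethoxy)-5-methyl-4-(prop-2-en-1-yloxy)benzoate | Cc1c(OCC=C)c(O/C(Cl)=C\Cl)c(C(OC)OC)c(C(=O)OC(C)(C)C)c1OCOC | intermediate
15 | chloroalkynyl ether: tert-butyl 3-[(chloroethynyl)oxy]-2-(dimethoxymethyl)-6-(methoxymethoxy)-5-methyl-4-(prop-2-en-1-yloxy)benzoate | Cc1c(OCC=C)c(OC#CCl)c(C(OC)OC)c(C(=O)OC(C)(C)C)c1OCOC | intermediate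
16 | lithium aryloxyacetylide: {[3-(tert-butoxycarbonyl)-2-(dimethoxymethyl)-4-(methoxymethoxy)-5-methyl-6-(prop-2-en-1-yloxy)phenoxy]ethynyl}lithium | Cc1c(OCC=C)c(OC#C[Li])c(C(OC)OC)c(C(=O)OC(C)(C)C)c1OCOC | intermediate
17 | tert-butyl 2-(dimethoxymethyl)-3-[(3-hydroxyprop-1-yn-1-yl)oxy]-6-(methoxymethoxy)-5-methyl-4-(prop-2-en-1-yloxy)benzoate | Cc1c(OCC=C)c(OC#CCO)c(C(OC)OC)c(C(=O)OC(C)(C)C)c1OCOC | intermediate
18 | dichlorodi(propan-2-yl)silane | CC(C)[Si](Cl)(Cl)C(C)C | starting material
19 | ethynyl(trimethyl)silane | C#C[Si](C)(C)C | starting material
20 | chlorosilyl ether: tert-butyl 3-[(3-{[chlorodi(propan-2-yl)silyl]oxy}prop-1-yn-1-yl)oxy]-2-(dimethoxymethyl)-6-(methoxymethoxy)-5-methyl-4-(prop-2-en-1-yloxy)benzoate | Cc1c(OCC=C)c(OC#CCO[Si](Cl)(C(C)C)C(C)C)c(C(OC)OC)c(C(=O)OC(C)(C)C)c1OCOC | intermediate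
21 | lithium trimethylsilylacetylide: [(trimethylsilyl)ethynyl]lithium | [Li]C#C[Si](C)(C)C | intermediate
22 | lithium silylynolate: lithium 2-(trimethylsilyl)ethynolate | [Li]OC#C[Si](C)(C)C | intermediate
23 | tert-butyl 2-(dimethoxymethyl)-3-[(3-{[di(propan-2-yl)({[(trimethylsilyl)ethynyl]oxy})silyl]oxy}prop-1-yn-1-yl)oxy]-6-(methoxymethoxy)-5-methyl-4-(prop-2-en-1-yloxy)benzoate | Cc1c(OCC=C)c(OC#CCO[Si](OC#C[Si](C)(C)C)(C(C)C)C(C)C)c(C(OC)OC)c(C(=O)OC(C)(C)C)c1OCOC | intermediate
24 | tert-butyl 2-(dimethoxymethyl)-3-[(3-{[di(propan-2-yl)({[(trimethylsilyl)ethynyl]oxy})silyl]oxy}prop-1-yn-1-yl)oxy]-4-hydroxy-6-(methoxymethoxy)-5-methylbenzoate | Cc1c(O)c(OC#CCO[Si](OC#C[Si](C)(C)C)(C(C)C)C(C)C)c(C(OC)OC)c(C(=O)OC(C)(C)C)c1OCOC | intermediate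
25 | but-2-ynoic acid | CC#CC(=O)O | starting material
26 | but-2-ynoic anhydride | CC#CC(=O)OC(=O)C#CC | intermediate
27 | key-step precursor: tert-butyl 4-(but-2-ynoyloxy)-2-(dimethoxymethyl)-3-[(3-{[di(propan-2-yl)({[(trimethylsilyl)ethynyl]oxy})silyl]oxy}prop-1-yn-1-yl)oxy]-6-(methoxymethoxy)-5-methylbenzoate | C[Si](C)(C)C#CO[Si](C(C)C)(C(C)C)OCC#COc1c(OC(=O)C#CC)c(C)c(OCOC)c(C(=O)OC(C)(C)C)c1C(OC)OC | intermediate
28 | key-step product: silicon-bridged depsidone; ring A a1–O–Si(iPr)2–O–CH2–a6 (4H-1,3,2-benzodioxasiline), a2 SiMe3, a3 Me; ring B b3 Me, b4 OCH2OMe, b5 CO2tBu, b6 CH(OMe)2 | C[Si](C)(C)c1c(C)c2c(c3c1O[Si](C(C)C)(C(C)C)OC3)Oc1c(c(C)c(OCOC)c(C(=O)OC(C)(C)C)c1C(OC)OC)OC2=O | intermediate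
29 | depsidone phenol–alcohol; ring A a1 OH, a2 SiMe3, a3 Me, a6 CH2OH; ring B as in 28 | C[Si](C)(C)c1c(C)c2c(c(CO)c1O)Oc1c(c(C)c(OCOC)c(C(=O)OC(C)(C)C)c1C(OC)OC)OC2=O | intermediate
30 | depsidone methyl ether; ring A a1 OMe, a2 SiMe3, a3 Me, a6 CH2OH; ring B as in 28 | C[Si](C)(C)c1c(C)c2c(c(CO)c1OC)Oc1c(c(C)c(OCOC)c(C(=O)OC(C)(C)C)c1C(OC)OC)OC2=O | intermediate
31 | racemic target lactol | COc1cc(C)c2c(c1CO)Oc1c(c(C)c(O)c3c1C(O)OC3=O)OC2=O | intermediate
32 | racemic lactol monoacetate (a6 CH2OAc) | COc1cc(C)c2c(c1COC(C)=O)Oc1c(c(C)c(O)c3c1C(O)OC3=O)OC2=O | intermediate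
33 | (R)-lactol acetate with a6 CH2OAc | COc1cc(C)c2c(c1COC(C)=O)Oc1c(c(C)c(O)c3c1[C@H](OC(C)=O)OC3=O)OC2=O | intermediate
34 | target, (R) at the lactol carbon | COc1cc(C)c2c(c1CO)Oc1c(c(C)c(O)c3c1[C@H](O)OC3=O)OC2=O | target

## Step count and least certain steps

Total: 18 steps. Longest linear sequence: 18 steps (1 to 34); 11, 18, 19 and 25 are purchased and enter directly.

Step 13 (key step, proposed new method). Most likely failures: oligomerisation or a stalled metallacycle because closing the seven-membered lactone tether is strained; catalyst-induced loss of the silyl ynol ether (silyl shift to a ketene, hydration); and slow insertion next to the bulky C-silyl group. The fallback builds the depsidone from two arenes by known reactions; it sets out from 10 and returns at 31. Compound 10 is acetalised (conditions of step 8) to the hydroxy acetal F4. Separately, purchased 1-fluoro-3-methoxy-5-methylbenzene F1 is lithiated between fluorine and methoxy (n-BuLi) and formylated (DMF) to 2-fluoro-6-methoxy-4-methylbenzaldehyde F2. After in situ protection of the formyl group as its lithium amino alkoxide, F2 is lithiated next to fluorine (s-BuLi) and trapped with allyl chloroformate to give the allyl ester F3. Nucleophilic aromatic substitution of the doubly activated fluoride of F3 by the phenoxide of F4 (Cs2CO3, DMF) gives the diaryl ether aldehyde F5. NaBH4 reduces its only free aldehyde to the diaryl ether alcohol F6. Pd(PPh3)4 with morpholine removes both allyl groups to give the hydroxy acid F7. Lactonisation (2-chloro-1-methylpyridinium iodide, Et3N, high dilution) closes the seven-membered ring to the depsidone F8, which the conditions of step 16 convert into 31.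

Step 10. Most likely failures: capture of the chlorosilane by the lithium tert-butoxide formed in the acetylide oxidation, and silylation at carbon or later oxygen-to-carbon silyl migration, both of which drain material into ketene-type products. The fallback sets out from 20 and returns at 23: the ynolate 22 is generated instead by deprotonation of (trimethylsilyl)ketene F9 with n-BuLi at −100 °C, which produces no competing alkoxide, and is silylated by 20 as before.

Step 6. Most likely failure: incomplete formylation, because the only free ortho position is shielded and deactivated by the neighbouring tert-butyl ester. The fallback sets out from 8 and returns at 10: silylation (tert-butyldimethylsilyl chloride, imidazole) gives the silyl ether F10; ester-directed magnesiation of the only ring C–H with TMPMgCl·LiCl (the magnesium chloride 2,2,6,6-tetramethylpiperidide–lithium chloride base) gives the arylmagnesium chloride F11; DMF converts it into the silyl-protected aldehyde F12; Bu4NF with AcOH then frees the phenol 10.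

Step 16. Most likely failures: ionisation of the electron-rich benzylic alcohol in strong acid (self-alkylation, trifluoroacetylation) and partial acidolysis of the aryl ester. The fallback sets out from 30 and returns at 32: acetylation (Ac2O, pyridine) gives the benzylic acetate F13, in which ionisation of the benzylic C–O bond is suppressed; the same acid treatment then gives 32, which enters step 17.

Step 17. Most likely failures: too little enantioselection, racemisation of the lactol slower than its acylation (leaving a simple kinetic resolution), or preference of the enzyme for the wrong enantiomer. The fallback sets out from 31 and returns at 33: Ac2O and pyridine at 0 °C give the racemic diacetate F14, which is configurationally stable; its enantiomers are separated by preparative chromatography on a chiral stationary phase. The (R) enantiomer is 33. The (S)-diacetate F15 is deacetylated under the conditions of step 18 back to 31, which racemises and is recycled.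

## Further compounds

F1 | step 13 | 1-fluoro-3-methoxy-5-methylbenzene (purchased) | COc1cc(C)cc(F)c1
F2 | step 13 | 2-fluoro-6-methoxy-4-methylbenzaldehyde | COc1cc(C)cc(F)c1C=O
F3 | step 13 | prop-2-en-1-yl 2-fluoro-3-formyl-4-methoxy-6-methylbenzoate | COc1cc(C)c(C(=O)OCC=C)c(F)c1C=O
F4 | step 13 | tert-butyl 2-(dimethoxymethyl)-3-hydroxy-6-(methoxymethoxy)-5-methyl-4-(prop-2-en-1-yloxy)benzoate | Cc1c(OCC=C)c(O)c(C(OC)OC)c(C(=O)OC(C)(C)C)c1OCOC
F5 | step 13 | diaryl ether aldehyde (a5–O–b1; a4 CO2allyl; a6 CHO; ring B as in F4) | COc1cc(C)c(C(=O)OCC=C)c(Oc2c(OCC=C)c(C)c(OCOC)c(C(=O)OC(C)(C)C)c2C(OC)OC)c1C=O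
F6 | step 13 | diaryl ether alcohol (a6 CH2OH) | COc1cc(C)c(C(=O)OCC=C)c(Oc2c(OCC=C)c(C)c(OCOC)c(C(=O)OC(C)(C)C)c2C(OC)OC)c1CO
F7 | step 13 | hydroxy acid (a4 CO2H; b2 OH) | COc1cc(C)c(C(=O)O)c(Oc2c(O)c(C)c(OCOC)c(C(=O)OC(C)(C)C)c2C(OC)OC)c1CO
F8 | step 13 | depsidone with a1 OMe, a2 H, a6 CH2OH and protected ring B | COc1cc(C)c2c(c1CO)Oc1c(c(C)c(OCOC)c(C(=O)OC(C)(C)C)c1C(OC)OC)OC2=O
F9 | step 10 | (trimethylsilyl)ketene | C[Si](C)(C)C=C=O
F10 | step 6 | tert-butyl 5-[(tert-butyldimethylsilyl)oxy]-2-(methoxymethoxy)-3-methyl-4-(prop-2-en-1-yloxy)benzoate | Cc1c(OCC=C)c(O[Si](C)(C)C(C)(C)C)cc(C(=O)OC(C)(C)C)c1OCOC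
F11 | step 6 | arylmagnesium chloride at b6 of F10 | Cc1c(OCC=C)c(O[Si](C)(C)C(C)(C)C)c([Mg]Cl)c(C(=O)OC(C)(C)C)c1OCOC
F12 | step 6 | tert-butyl 3-[(tert-butyldimethylsilyl)oxy]-2-formyl-6-(methoxymethoxy)-5-methyl-4-(prop-2-en-1-yloxy)benzoate | Cc1c(OCC=C)c(O[Si](C)(C)C(C)(C)C)c(C=O)c(C(=O)OC(C)(C)C)c1OCOC
F13 | step 16 | benzylic acetate of 30 | C[Si](C)(C)c1c(C)c2c(c(COC(C)=O)c1OC)Oc1c(c(C)c(OCOC)c(C(=O)OC(C)(C)C)c1C(OC)OC)OC2=O
F14 | step 17 | racemic diacetate | COc1cc(C)c2c(c1COC(C)=O)Oc1c(c(C)c(O)c3c1C(OC(C)=O)OC3=O)OC2=O
F15 | step 17 | (S)-diacetate | COc1cc(C)c2c(c1COC(C)=O)Oc1c(c(C)c(O)c3c1[C@@H](OC(C)=O)OC3=O)OC2=O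
A1 | alternative 1 | diaryl ether with ring B fused to the (R)-3-benzyloxyphthalide | C=CCOC(=O)c1c(C)cc(OC)c(CO[Si](C)(C)C(C)(C)C)c1Oc1c(O)c(C)c(O)c2c1[C@H](OCc3ccccc3)OC2=O
A2 | alternative 1 | 4-aryloxy-1-methoxy-2-methyl-1,3-bis(trimethylsilyloxy)buta-1,3-diene (aryl = ring A) | COC(O[Si](C)(C)C)=C(C)C(O[Si](C)(C)C)=COc1c(C(=O)OCC=C)c(C)cc(OC)c1CO[Si](C)(C)C(C)(C)C
A3 | alternative 1 | (R)-5-(benzyloxy)-3-bromofuran-2(5H)-one | O=C1O[C@@H](OCc2ccccc2)C=C1Br
A4 | alternative 2 | depsidone with a6 aldehyde, b4 benzyl ether and phthalide methylene | COc1cc(C)c2c(c1C=O)Oc1c(c(C)c(OCc4ccccc4)c3c1COC3=O)OC2=O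
A5 | alternative 2 | 7-(benzyloxy)-4,5-dihydroxy-6-methyl-2-benzofuran-1(3H)-one | Cc1c(O)c(O)c2c(c1OCc1ccccc1)C(=O)OC2
A6 | alternative 2 | 2-fluoro-3-iodo-6-methoxy-4-methylbenzaldehyde | COc1cc(C)c(I)c(F)c1C=O
A7 | alternative 2 | carbon monoxide | [C-]#[O+]
A8 | alternative 3 | protected target with the lactol as its (R)-O-benzyl acetal | COc1cc(C)c2c(c1CO[Si](C)(C)C(C)(C)C)Oc1c(c(C)c(OCc4ccccc4)c3c1[C@H](OCc5ccccc5)OC3=O)OC2=O
A9 | alternative 3 | depsidone ortho-bromo aldehyde (b5 Br, b6 CHO) | COc1cc(C)c2c(c1CO[Si](C)(C)C(C)(C)C)Oc1c(c(C)c(OCc3ccccc3)c(Br)c1C=O)OC2=O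
A10 | alternative 3 | benzyl alcohol | OCc1ccccc1
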